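**Retrosynthetic overview**
1. No ring is built, because both benzene rings are bought. The last changes are CHO → CH2OH and the diaryl ether C–O bond.
2. Diaryl ether: SNAr of the phenoxide of methyl 2,6-dihydroxy-4-methylbenzoate on a ring-B 2-nitrobenzaldehyde, with NO2 as the leaving group.
3. Prenyl ether: SNAr of prenol on the C–F bond ortho to the same NO2.
4. Key C–C bond (ring B–CHO): Cl3C⁻, a formyl-anion equivalent, replaces the H ortho to NO2 in 3-fluoro-4-nitroanisole (vicarious nucleophilic substitution). The CHCl2 group is then hydrolysed to CHO.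
5. One NO2 group does three jobs: it activates the C–H, activates the C–F, and finally leaves.

Assumption: the target has no stereocentre and no E/Z-isomeric double bond, so it is achiral and the route needs no stereocontrol.

**Step 1**
Reactants: 1 2-fluoro-4-methoxy-1-nitrobenzene; 2 chloroform
Product: 5 1-(dichloromethyl)-3-fluoro-5-methoxy-2-nitrobenzene, via sigma-H adduct 3 (not isolated), via dichlorobenzylic carbanion 4 (not isolated)
Conditions: t-BuOK (4 equiv), THF–DMF 1:1, −75 °C; 1 + CHCl3 (1.2 equiv) added in one portion, 1–2 min; then AcOH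
Reagents that add atoms: chloroform, ClC(Cl)Cl
Why: Vicarious nucleophilic substitution of hydrogen (Mąkosza reaction): Cl3C⁻, a masked formyl anion, attacks the only open acceptor carbon of 1 (the C–H ortho to NO2, since para is blocked by OMe and the other ortho site by F) to give 3 faster than fluoride is displaced, excess t-BuOK then removes HCl by β-elimination to give the nitrobenzylic carbanion 4, and the acid quench gives 5, so two carbons that are both normally acceptors (nitroarene C–H and formyl C) are joined and no stereocentre survives.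

**Step 2**
Reactants: 5 1-(dichloromethyl)-3-fluoro-5-methoxy-2-nitrobenzene
Product: 6 3-fluoro-5-methoxy-2-nitrobenzaldehyde
Conditions: 90% H2SO4, 70 °C, 1 h; then ice–water
Reagents that add atoms: water, O
Why: Acid-promoted hydrolysis of a benzal chloride (gem-dichloride to aldehyde through the α-chlorobenzyl cation and chlorohydrin), under which ArF, ArOMe and ArNO2 are inert and no stereocentre is formed.

**Step 3**
Reactants: 6 3-fluoro-5-methoxy-2-nitrobenzaldehyde; 7 3-methylbut-2-en-1-ol (prenol)
Product: 8 5-methoxy-3-[(3-methylbut-2-en-1-yl)oxy]-2-nitrobenzaldehyde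
Conditions: 7 (1.2 equiv), Cs2CO3 (1.5 equiv), DMF, 40 °C
Reagents that add atoms: 3-methylbut-2-en-1-ol, CC(C)=CCO
Why: Nucleophilic aromatic substitution (addition–elimination): the C–F carbon is ortho to NO2 and meta to OMe, so it is the most electrophilic ring position and fluoride the fastest nucleofuge, whereas the NO2-bearing carbon is deactivated by the para OMe and a carbonate base adds only reversibly to the non-enolisable aldehyde.

**Step 4**
Reactants: 8 5-methoxy-3-[(3-methylbut-2-en-1-yl)oxy]-2-nitrobenzaldehyde; 9 methyl 2,6-dihydroxy-4-methylbenzoate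
Product: 11 methyl 2-hydroxy-6-{2-(hydroxymethyl)-4-methoxy-6-[(3-methylbut-2-en-1-yl)oxy]phenoxy}-4-methylbenzoate, via diaryl ether aldehyde 10 (not isolated)
Conditions: 9 (1.5 equiv), Cs2CO3 (2 equiv), DMSO, 90 °C; then 0 °C, MeOH, NaBH4 (1 equiv); aq. NH4Cl
Reagents that add atoms: methyl 2,6-dihydroxy-4-methylbenzoate, COC(=O)c1c(O)cc(C)cc1O
Why: SNAr with nitrite as nucleofuge followed by chemoselective borohydride reduction: in 8 the NO2 group is twisted out of plane between CHO and O-prenyl and sits ortho to the formyl acceptor, the weakly basic phenoxide of symmetrical 9 can expel NO2⁻ but not MeO⁻ or prenyl-O⁻, the second OH of 9 stays chelated to the ester so mono-arylation dominates, and NaBH4 at 0 °C reduces only the aldehyde of 10 while ester, alkene and aryl ethers survive, giving an achiral product.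

**Compound list**
1 | 2-fluoro-4-methoxy-1-nitrobenzene (3-fluoro-4-nitroanisole) | COc1ccc([N+](=O)[O-])c(F)c1 | starting material
2 | chloroform | ClC(Cl)Cl | starting material
3 | potassium nitronate σH-adduct of 1 and Cl3C⁻ (racemic, transient) | [K+].COC1=CC(C(Cl)(Cl)Cl)C(=[N+]([O-])[O-])C(F)=C1 | intermediate (not isolated)
4 | potassium dichloro(3-fluoro-5-methoxy-2-nitrophenyl)methanide | [K+].COc1cc(F)c([N+](=O)[O-])c([C-](Cl)Cl)c1 | intermediate (not isolated)
5 | 1-(dichloromethyl)-3-fluoro-5-methoxy-2-nitrobenzene | COc1cc(F)c([N+](=O)[O-])c(C(Cl)Cl)c1 | intermediate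
6 | 3-fluoro-5-methoxy-2-nitrobenzaldehyde | COc1cc(F)c([N+](=O)[O-])c(C=O)c1 | intermediate
7 | 3-methylbut-2-en-1-ol (prenol) | CC(C)=CCO | starting material
8 | 5-methoxy-3-[(3-methylbut-2-en-1-yl)oxy]-2-nitrobenzaldehyde | COc1cc(OCC=C(C)C)c([N+](=O)[O-])c(C=O)c1 | intermediate
9 | methyl 2,6-dihydroxy-4-methylbenzoate | COC(=O)c1c(O)cc(C)cc1O | starting material
10 | methyl 2-{2-formyl-4-methoxy-6-[(3-methylbut-2-en-1-yl)oxy]phenoxy}-6-hydroxy-4-methylbenzoate | COC(=O)c1c(O)cc(C)cc1Oc1c(C=O)cc(OC)cc1OCC=C(C)C | intermediate (not isolated)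
11 | methyl 2-hydroxy-6-{2-(hydroxymethyl)-4-methoxy-6-[(3-methylbut-2-en-1-yl)oxy]phenoxy}-4-methylbenzoate | COC(=O)c1c(O)cc(C)cc1Oc1c(CO)cc(OC)cc1OCC=C(C)C | target

**Total step count:** 4. **Longest linear sequence:** 4 (1 → 5 → 6 → 8 → 11).

**Steps most likely to fail**

Step 1 is the riskiest.
- Cl3C⁻ is a fully substituted carbanion that must enter next to NO2.
- The para OMe lowers the electrophilicity of 1.
- Cl3C⁻ decays to dichlorocarbene within minutes.

The fallback sets out from 1 and comes back at 6. It swaps the vicarious mechanism for an oxidative one and uses a smaller, secondary acyl-anion equivalent. 2-Lithio-1,3-dithiane (1,3-dithiane, n-BuLi, THF, −78 °C) is added to 1. The σH-adduct is oxidised in the same flask with DDQ after a few minutes, before fluoride can be displaced. This gives 2-(3-fluoro-5-methoxy-2-nitrophenyl)-1,3-dithiane F1. MeI and CaCO3 in aqueous MeCN at 40 °C then unmask it to aldehyde 6.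

Step 4 is the second risk.
- The carbon that loses NO2 is para to OMe and has only one formyl activator.
- The chelated phenoxide of 9 is a weak nucleophile.
- The nitrite set free, or prenyl transfer from 8, may consume material.

The fallback sets out from 8 and comes back at 10. It makes the C–O bond intramolecularly.
- The α-effect nucleophile from (E)-benzaldehyde oxime (K2CO3, DMSO, 60 °C) replaces NO2 and then collapses with loss of benzonitrile. This gives 2-hydroxy-5-methoxy-3-[(3-methylbut-2-en-1-yl)oxy]benzaldehyde F3.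
- DCC esterification with 2,6-dihydroxy-4-methylbenzoic acid in toluene gives the depside 2-formyl-4-methoxy-6-[(3-methylbut-2-en-1-yl)oxy]phenyl 2,6-dihydroxy-4-methylbenzoate F4.
- K2CO3 in DMSO at room temperature triggers a Smiles rearrangement through a six-membered spiro-Meisenheimer complex. This gives 2-{2-formyl-4-methoxy-6-[(3-methylbut-2-en-1-yl)oxy]phenoxy}-6-hydroxy-4-methylbenzoic acid F5.
- MeI and KHCO3 in DMF esterify F5 to 10, which is reduced with NaBH4 as before.

Step 3 is the third risk.
- The alkoxide may add to the aldehyde.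
- It may attack the NO2-bearing carbon.
- It may exchange the para OMe.

The fallback sets out from 6 and comes back at 8. It reverses the roles in the O–C(prenyl) bond. Aqueous KOH in DMSO at room temperature to 40 °C replaces fluoride by hydroxide, giving 3-hydroxy-5-methoxy-2-nitrobenzaldehyde F2. Its acidic phenol is then alkylated with prenyl bromide and K2CO3 in acetone (Williamson ether synthesis) to give 8.

**Further compounds**
F1 | step 1 | 2-(3-fluoro-5-methoxy-2-nitrophenyl)-1,3-dithiane | COc1cc(F)c([N+](=O)[O-])c(C2SCCCS2)c1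
F2 | step 3 | 3-hydroxy-5-methoxy-2-nitrobenzaldehyde | COc1cc(O)c([N+](=O)[O-])c(C=O)c1
F3 | step 4 | 2-hydroxy-5-methoxy-3-[(3-methylbut-2-en-1-yl)oxy]benzaldehyde | COc1cc(C=O)c(O)c(OCC=C(C)C)c1
F4 | step 4 | 2-formyl-4-methoxy-6-[(3-methylbut-2-en-1-yl)oxy]phenyl 2,6-dihydroxy-4-methylbenzoate | Cc1cc(O)c(C(=O)Oc2c(C=O)cc(OC)cc2OCC=C(C)C)c(O)c1
F5 | step 4 | 2-{2-formyl-4-methoxy-6-[(3-methylbut-2-en-1-yl)oxy]phenoxy}-6-hydroxy-4-methylbenzoic acid | Cc1cc(O)c(C(=O)O)c(Oc2c(C=O)cc(OC)cc2OCC=C(C)C)c1
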